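**Retrosynthetic overview**

- Locants: ring C1(isopropenyl C11(=C12)C13)–C2–C3=C4(C14)–C5–C6–C7–C8(C15)–C9–C10. The strategy rests on the ten-membered carbocycle, in which C9 (at the ketone level) and the C11=C12 olefin on C1 are γ,δ-related through C10, a Claisen retron.
- Key disconnection: C10–C1, by [3,3] ring contraction of a twelve-membered 2-methylidene oxacycle whose allylic C12–O bond carries a silyl group on C12 as stereochemical relay.
- The oxacycle comes from the lactone C9(=O)–O–C12 (macrolactonisation, then Petasis methylenation). The seco acid is built by C7=C8 cross-metathesis, C1–C2 alkenylalane/allyl chloride coupling and C4–C5 Negishi coupling on a butynediol-derived vinyl iodide; C12 is set by acylsilane reduction.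
- Ring order: twelve-membered lactone (step 14), ten-membered carbocycle (step 16), oxirane last (step 25). After the key step: C14 to the methyl ester, protodesilylation, C9 reduction and acetate, C15 ester.

Key step: step 16

Remark 1: the relay silicon is dimethylphenylsilyl (introduced with PhMe2SiLi) and the C15 ether is TBDPS (inert to the acid used for protodesilylation); both are spectators of the key step.
Remark 2 (assumption): (+)-DIP-Cl is taken to reduce the α,β-unsaturated acylsilane with the sense known for saturated acylsilanes (silicon as the large group), i.e. to the (S)-carbinol.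

**Route**

Step 1
Reactants: 1 but-2-yne-1,4-diol
Product: 2 4-[(4-methoxybenzyl)oxy]but-2-yn-1-ol
Conditions: NaH (1 equiv), PMBCl (1 equiv), n-Bu4NI (cat.), THF/DMF, 0 °C to rt; diol in threefold excess
Reagents that add atoms: 4-methoxybenzyl chloride, COc1ccc(CCl)cc1
Why: Williamson etherification of the mono-alkoxide, the excess of diol keeping dialkylation low and being removed with water.

Step 2
Reactants: 2 4-[(4-methoxybenzyl)oxy]but-2-yn-1-ol
Product: 4 (2Z)-3-iodo-4-[(4-methoxybenzyl)oxy]but-2-en-1-ol, via cyclic alkenylalanate 3 (not isolated)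
Conditions: Red-Al, THF, 0 °C to rt; then I2, THF, −78 to 0 °C
Reagents that add atoms: iodine, II
Why: Hydroxyl-directed trans-hydroalumination of the propargylic alcohol places aluminium on the carbon remote from the free OH inside a five-membered alanate, and iodinolysis with retention should give the Z-iodide with CH2OPMB trans to C2.

Step 3
Reactants: 4 (2Z)-3-iodo-4-[(4-methoxybenzyl)oxy]but-2-en-1-ol; 5 but-3-en-1-ylzinc bromide
Product: 6 (2E)-3-{[(4-methoxybenzyl)oxy]methyl}hepta-2,6-dien-1-ol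
Conditions: PdCl2(dppf) (5 mol %), 5 (3 equiv), THF, rt to 45 °C
Reagents that add atoms: none
Why: Negishi sp2–sp3 coupling proceeds with retention at the alkenyl iodide (excess zinc reagent covers the free hydroxyl), so the C5–C7 chain ends up cis to C2.

Step 4
Reactants: 6 (2E)-3-{[(4-methoxybenzyl)oxy]methyl}hepta-2,6-dien-1-ol
Product: 8 (2E)-1-chloro-3-{[(4-methoxybenzyl)oxy]methyl}hepta-2,6-diene, via allylic mesylate 7 (not isolated)
Conditions: MsCl, 2,6-lutidine, LiCl, DMF, 0 °C
Reagents that add atoms: methanesulfonyl chloride, CS(=O)(=O)Cl; lithium chloride, [Li+].[Cl-]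
Why: Collington–Meyers chlorination, in which chloride displaces the primary allylic mesylate by SN2 without allylic transposition or loss of olefin geometry.

Step 5
Reactants: 9 prop-2-yn-1-ol; 8 (2E)-1-chloro-3-{[(4-methoxybenzyl)oxy]methyl}hepta-2,6-diene
Product: 11 (2E,5E)-6-{[(4-methoxybenzyl)oxy]methyl}-2-methyldeca-2,5,9-trien-1-ol, via alkenylalane 10 (not isolated)
Conditions: 9, Me3Al, Cp2ZrCl2 (0.25 equiv), CH2Cl2, 0 °C to rt; then 8, Pd(PPh3)4 (5 mol %), THF, rt
Reagents that add atoms: trimethylaluminium, C[Al](C)C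
Why: Negishi zirconium-catalysed syn-carboalumination sets the E-C1=C11 olefin (methyl and aluminium cis), and palladium-catalysed alkenyl–allyl coupling at the unsubstituted allyl terminus keeps both olefin geometries and gives the skipped diene.

Step 6
Reactants: 11 (2E,5E)-6-{[(4-methoxybenzyl)oxy]methyl}-2-methyldeca-2,5,9-trien-1-ol
Product: 12 (2E,5E)-6-{[(4-methoxybenzyl)oxy]methyl}-2-methyldeca-2,5,9-trienal
Conditions: MnO2, CH2Cl2, rt
Reagents that add atoms: none
Why: Manganese dioxide oxidises only the allylic alcohol and leaves the skipped diene out of conjugation.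

Step 7
Reactants: 12 (2E,5E)-6-{[(4-methoxybenzyl)oxy]methyl}-2-methyldeca-2,5,9-trienal
Product: 13 rac-(2E,5E)-1-[dimethyl(phenyl)silyl]-6-{[(4-methoxybenzyl)oxy]methyl}-2-methyldeca-2,5,9-trien-1-ol
Conditions: PhMe2SiLi, THF, −78 °C; AcOH quench at −78 °C
Reagents that add atoms: dimethylphenylsilyllithium, [Li][Si](C)(C)c1ccccc1
Why: 1,2-Addition of the silyllithium to the aldehyde is fast at −78 °C and the cold acidic quench forestalls Brook rearrangement; the carbinol forms racemic and is corrected in steps 8 and 9.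

Step 8
Reactants: 13 rac-(2E,5E)-1-[dimethyl(phenyl)silyl]-6-{[(4-methoxybenzyl)oxy]methyl}-2-methyldeca-2,5,9-trien-1-ol
Product: 14 (2E,5E)-1-[dimethyl(phenyl)silyl]-6-{[(4-methoxybenzyl)oxy]methyl}-2-methyldeca-2,5,9-trien-1-one
Conditions: Dess–Martin periodinane, NaHCO3, CH2Cl2, 0 °C, dark
Reagents that add atoms: none
Why: Dess–Martin oxidation of an α-silyl carbinol to the acylsilane under buffered, non-basic conditions.

Step 9
Reactants: 14 (2E,5E)-1-[dimethyl(phenyl)silyl]-6-{[(4-methoxybenzyl)oxy]methyl}-2-methyldeca-2,5,9-trien-1-one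
Product: 15 (1S,2E,5E)-1-[dimethyl(phenyl)silyl]-6-{[(4-methoxybenzyl)oxy]methyl}-2-methyldeca-2,5,9-trien-1-ol
Conditions: (+)-DIP-Cl (1.5 equiv), THF, −25 to 0 °C; CH3CHO; aq. NaHCO3
Reagents that add atoms: none
Why: Asymmetric reduction of an acylsilane with B-chlorodiisopinocampheylborane, in which silicon takes the place of the large group in the six-membered boat transition state, so the (+)-reagent should deliver the (S)-carbinol (Si > O > C).

Step 10
Reactants: 16 2-methylidenepropane-1,3-diol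
Product: 17 2-{[(tert-butyldiphenylsilyl)oxy]methyl}prop-2-en-1-ol
Conditions: NaH (1 equiv), TBDPSCl (1 equiv), THF, 0 °C to rt
Reagents that add atoms: tert-butyl(chloro)diphenylsilane, CC(C)(C)[Si](Cl)(c1ccccc1)c1ccccc1
Why: Monosilylation of a symmetric diol through its mono-sodium alkoxide.

Step 11
Reactants: 17 2-{[(tert-butyldiphenylsilyl)oxy]methyl}prop-2-en-1-ol
Product: 18 2-{[(tert-butyldiphenylsilyl)oxy]methyl}prop-2-enal
Conditions: MnO2, CH2Cl2, rt
Reagents that add atoms: none
Why: Manganese dioxide oxidation of the allylic alcohol to the 2-substituted acrolein.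

Step 12
Reactants: 15 (1S,2E,5E)-1-[dimethyl(phenyl)silyl]-6-{[(4-methoxybenzyl)oxy]methyl}-2-methyldeca-2,5,9-trien-1-ol; 18 2-{[(tert-butyldiphenylsilyl)oxy]methyl}prop-2-enal
Product: 19 (2E,6E,9E,11S)-2-{[(tert-butyldiphenylsilyl)oxy]methyl}-11-[dimethyl(phenyl)silyl]-11-hydroxy-6-{[(4-methoxybenzyl)oxy]methyl}-10-methylundeca-2,6,9-trienal
Conditions: Hoveyda–Grubbs II (5–10 mol %), 18 (3 equiv), CH2Cl2, 40 °C
Reagents that add atoms: none
Why: Olefin cross-metathesis of the terminal alkene with a 2-substituted acrolein in excess should give the trisubstituted enal with C6 trans to the formyl group, the trisubstituted olefins and the free carbinol being inert to the catalyst.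

Step 13
Reactants: 19 (2E,6E,9E,11S)-2-{[(tert-butyldiphenylsilyl)oxy]methyl}-11-[dimethyl(phenyl)silyl]-11-hydroxy-6-{[(4-methoxybenzyl)oxy]methyl}-10-methylundeca-2,6,9-trienal
Product: 20 (2E,6E,9E,11S)-2-{[(tert-butyldiphenylsilyl)oxy]methyl}-11-[dimethyl(phenyl)silyl]-11-hydroxy-6-{[(4-methoxybenzyl)oxy]methyl}-10-methylundeca-2,6,9-trienoic acid (seco acid)
Conditions: NaClO2, NaH2PO4, 2-methylbut-2-ene, t-BuOH/H2O, 0 °C to rt
Reagents that add atoms: sodium chlorite, [Na+].[O-]Cl=O
Why: Pinnick oxidation converts the enal into the acid without touching the olefins, the ethers or the secondary α-silyl carbinol.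

Step 14
Reactants: 20 seco acid
Product: 22 (3E,7E,10E,12S)-3-{[(tert-butyldiphenylsilyl)oxy]methyl}-12-[dimethyl(phenyl)silyl]-7-{[(4-methoxybenzyl)oxy]methyl}-11-methyl-1-oxacyclododeca-3,7,10-trien-2-one, via mixed anhydride 21 (not isolated)
Conditions: 2-methyl-6-nitrobenzoic anhydride, DMAP, CH2Cl2, rt, slow addition (about 1 mM)
Reagents that add atoms: 2-methyl-6-nitrobenzoic anhydride, Cc1cccc([N+](=O)[O-])c1C(=O)OC(=O)c1c(C)cccc1[N+](=O)[O-]
Why: Shiina macrolactonisation through the mixed anhydride at high dilution, with the C12 hydroxyl as the only nucleophile, closes the twelve-membered ring with retention at C12.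

Step 15
Reactants: 22 twelve-membered lactone
Product: 23 (3E,7E,10E,12S)-3-{[(tert-butyldiphenylsilyl)oxy]methyl}-12-[dimethyl(phenyl)silyl]-7-{[(4-methoxybenzyl)oxy]methyl}-11-methyl-2-methylidene-1-oxacyclododeca-3,7,10-triene
Conditions: Cp2TiMe2 (3 equiv), toluene, 70 °C, dark; filtration through basic alumina
Reagents that add atoms: dimethyltitanocene, C[Ti](C)(C1C=CC=C1)C1C=CC=C1
Why: Petasis methylenation of the only carbonyl group gives the exocyclic enol ether under conditions free of acid and Lewis acid.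

Step 16
Reactants: 23 twelve-membered 2-methylidene allyl vinyl ether
Product: 24 (2E,6E,9S)-2-{[(tert-butyldiphenylsilyl)oxy]methyl}-9-{(1E)-1-[dimethyl(phenyl)silyl]prop-1-en-2-yl}-6-{[(4-methoxybenzyl)oxy]methyl}cyclodeca-2,6-dien-1-one
Conditions: toluene (degassed, 5 mM), base-washed sealed tube with a trace of K2CO3, 110 °C
Reagents that add atoms: none
Why: Proposed new method: thermal Claisen ([3,3]) rearrangement of the cyclic allyl vinyl ether C10H2=C9–O–C12–C11=C1, in which C10 bonds to C1 while the allylic C12–O bond breaks and C9 becomes the ketone; the closest known reactions are the methylenation/Claisen rearrangement of alkenyl-substituted lactones and the Ireland–Claisen ring contraction of macrocyclic allylic lactones. The ten-membered carbocycle closes by contraction of the twelve-membered oxacycle: the new bond bridges C9 and C1 through the exocyclic C10 while O, C12 and C11 leave the ring and become the C1 side chain, so the closure is templated by the existing macrocycle. The one new stereocentre, C1, is set by suprafacial 1,3-transfer from (S)-C12: the six-membered array places the silyl group pseudoequatorial, because the pseudoaxial alternative meets the C8 substituent on C9 in a 1,3-diaxial contact, and with the E geometry of C1=C11 (C2 pseudoequatorial) this fixes the olefin face that C10 attacks; as C10 carries two hydrogens, chair and boat arrays lead to the same C1 configuration. The selectivity needed is [3,3] shift over hydrolysis of the 2-alkoxydiene and over Cope rearrangement of the 1,5-diene product, secured by excluding acid and using the lowest temperature that turns the substrate over; a [1,5]-hydrogen shift in the alkoxydiene is excluded because C6 is trans to C9 on C7=C8. The geometries of C7=C8 and C3=C4 are untouched and silicon ends up on an E-vinylsilane for removal in step 21.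

Step 17
Reactants: 24 cyclodecadienone with vinylsilane side chain
Product: 25 (2E,6E,9S)-2-{[(tert-butyldiphenylsilyl)oxy]methyl}-9-{(1E)-1-[dimethyl(phenyl)silyl]prop-1-en-2-yl}-6-(hydroxymethyl)cyclodeca-2,6-dien-1-one
Conditions: DDQ, CH2Cl2/pH 7 buffer, 0 °C
Reagents that add atoms: none
Why: Oxidative cleavage of the 4-methoxybenzyl ether with DDQ, to which the silyl ether, the enone and the vinylsilane are inert.

Step 18
Reactants: 25 C14 alcohol
Product: 26 (2E,6E,9S)-2-{[(tert-butyldiphenylsilyl)oxy]methyl}-9-{(1E)-1-[dimethyl(phenyl)silyl]prop-1-en-2-yl}-6-formylcyclodeca-2,6-dien-1-one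
Conditions: MnO2, CH2Cl2, rt
Reagents that add atoms: none
Why: Manganese dioxide oxidation of the allylic alcohol gives the enal with C2 trans to the formyl group, the favoured geometry.

Step 19
Reactants: 26 C14 aldehyde
Product: 27 (2E,6E,9S)-2-{[(tert-butyldiphenylsilyl)oxy]methyl}-6-carboxy-9-{(1E)-1-[dimethyl(phenyl)silyl]prop-1-en-2-yl}cyclodeca-2,6-dien-1-one
Conditions: NaClO2, NaH2PO4, 2-methylbut-2-ene, t-BuOH/H2O, 0 °C to rt
Reagents that add atoms: sodium chlorite, [Na+].[O-]Cl=O
Why: Pinnick oxidation of the enal to the acid, the scavenger protecting the vinylsilane from hypochlorous acid.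

Step 20
Reactants: 27 C14 acid
Product: 28 (2E,6E,9S)-2-{[(tert-butyldiphenylsilyl)oxy]methyl}-9-{(1E)-1-[dimethyl(phenyl)silyl]prop-1-en-2-yl}-6-(methoxycarbonyl)cyclodeca-2,6-dien-1-one
Conditions: MeI, KHCO3, DMF, rt
Reagents that add atoms: iodomethane, CI
Why: SN2 O-methylation of the carboxylate under bicarbonate, chosen over a diazoalkane so that the strained enone cannot undergo dipolar cycloaddition.

Step 21
Reactants: 28 methyl ester with vinylsilane
Product: 29 (2E,6E,9S)-2-{[(tert-butyldiphenylsilyl)oxy]methyl}-6-(methoxycarbonyl)-9-(prop-1-en-2-yl)cyclodeca-2,6-dien-1-one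
Conditions: TFA (5 equiv), CH2Cl2, 0 °C, short contact; aq. NaHCO3
Reagents that add atoms: none
Why: Ipso-protodesilylation of the vinylsilane: protonation at C12 gives the tertiary β-silyl cation at C11, which loses silicon to leave the isopropenyl group, both ring olefins now being electron-poor and unable to engage the cation.

Step 22
Reactants: 29 isopropenyl enone
Product: 30 methyl (1S,2E,6E,9S)-2-{[(tert-butyldiphenylsilyl)oxy]methyl}-1-hydroxy-9-(prop-1-en-2-yl)cyclodeca-2,6-diene-6-carboxylate (ring numbered from the carbinol carbon; 9S at C9 in project locants)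
Conditions: (R)-Me-CBS (0.3 equiv), catecholborane, toluene, −78 °C
Reagents that add atoms: none
Why: Corey–Bakshi–Shibata reduction with the alkenyl carbon C8 as large and C10H2 as small substituent, so that the (R)-catalyst should give the 9S alcohol; catecholborane does not hydroborate the isopropenyl group at this temperature.

Step 23
Reactants: 30 C9 alcohol
Product: 31 the acetate of 30 (9S)
Conditions: Ac2O, pyridine, DMAP (cat.), CH2Cl2, 0 °C
Reagents that add atoms: acetic anhydride, CC(=O)OC(C)=O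
Why: Acetylation of the secondary allylic alcohol with retention at C9.

Step 24
Reactants: 31 C9 acetate
Product: 32 methyl (1S,2E,6E,9S)-1-acetoxy-2-(hydroxymethyl)-9-(prop-1-en-2-yl)cyclodeca-2,6-diene-6-carboxylate
Conditions: HF·pyridine, pyridine, THF, 0 °C to rt
Reagents that add atoms: none
Why: Fluoride cleavage of the silyl ether under buffered acidic conditions, which avoid migration of the C9 acetate to the freed primary hydroxyl.

Step 25
Reactants: 32 C15 allylic alcohol
Product: 33 the 7R,8S epoxide of 32 (project locants 1S,7R,8S,9S; C15 hydroxymethyl on the oxirane carbon C8)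
Conditions: Ti(OiPr)4 (0.2 equiv), L-(+)-DET (0.25 equiv), t-BuOOH, 4 Å MS, CH2Cl2, −20 °C
Reagents that add atoms: tert-butyl hydroperoxide, CC(C)(C)OO
Why: Katsuki–Sharpless asymmetric epoxidation of the primary allylic alcohol: with L-(+)-tartrate the oxygen should go to the olefin face that gives the 7R,8S oxirane (the sense that turns allyl alcohol into (S)-glycidol), and the trans arrangement of C6 and C9 is carried over stereospecifically.

Step 26
Reactants: 33 epoxy alcohol; 34 (R)-2-methylbutanoic acid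
Product: 36 target CNP0352790.1 (1S,7R,8S,9S; C9 acetate; C14 methyl ester; C15 (2R)-2-methylbutanoate), via O-acylisourea 35 (not isolated)
Conditions: EDC·HCl, DMAP (cat.), CH2Cl2, 0 °C to rt
Reagents that add atoms: 1-ethyl-3-(3-dimethylaminopropyl)carbodiimide, CCN=C=NCCCN(C)C
Why: Carbodiimide (Steglich) esterification of the primary alcohol at low temperature with catalytic DMAP, which should keep the α-stereocentre of the acid and the epoxy alcohol intact.

**Compound list**

1 | but-2-yne-1,4-diol | OCC#CCO | starting material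
2 | 4-[(4-methoxybenzyl)oxy]but-2-yn-1-ol | OCC#CCOCc1ccc(OC)cc1 | intermediate
3 | sodium cyclic (Z)-alkenylalanate from 2 (five-membered O–Al–C=C–C ring, two 2-methoxyethoxy groups on Al) | [Na+].COCCO[Al-]1(OCCOC)OCC=C1COCc1ccc(OC)cc1 | intermediate (not isolated)
4 | (2Z)-3-iodo-4-[(4-methoxybenzyl)oxy]but-2-en-1-ol | OC/C=C(\I)COCc1ccc(OC)cc1 | intermediate
5 | but-3-en-1-ylzinc bromide | C=CCC[Zn]Br | starting material
6 | (2E)-3-{[(4-methoxybenzyl)oxy]methyl}hepta-2,6-dien-1-ol | OC/C=C(\CCC=C)COCc1ccc(OC)cc1 | intermediate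
7 | (2E)-3-{[(4-methoxybenzyl)oxy]methyl}hepta-2,6-dien-1-yl methanesulfonate | CS(=O)(=O)OC/C=C(\CCC=C)COCc1ccc(OC)cc1 | intermediate (not isolated)
8 | (2E)-1-chloro-3-{[(4-methoxybenzyl)oxy]methyl}hepta-2,6-diene | ClC/C=C(\CCC=C)COCc1ccc(OC)cc1 | intermediate
9 | prop-2-yn-1-ol | C#CCO | starting material
10 | (E)-3-[(dimethylalumanyl)oxy]-2-methylprop-1-en-1-yl(dimethyl)alumane | C[Al](C)OC/C(C)=C/[Al](C)C | intermediate (not isolated)
11 | (2E,5E)-6-{[(4-methoxybenzyl)oxy]methyl}-2-methyldeca-2,5,9-trien-1-ol | OC/C(C)=C/C/C=C(\CCC=C)COCc1ccc(OC)cc1 | intermediate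
12 | (2E,5E)-6-{[(4-methoxybenzyl)oxy]methyl}-2-methyldeca-2,5,9-trienal | O=C/C(C)=C/C/C=C(\CCC=C)COCc1ccc(OC)cc1 | intermediate
13 | rac-(2E,5E)-1-[dimethyl(phenyl)silyl]-6-{[(4-methoxybenzyl)oxy]methyl}-2-methyldeca-2,5,9-trien-1-ol | OC([Si](C)(C)c1ccccc1)/C(C)=C/C/C=C(\CCC=C)COCc1ccc(OC)cc1 | intermediate
14 | (2E,5E)-1-[dimethyl(phenyl)silyl]-6-{[(4-methoxybenzyl)oxy]methyl}-2-methyldeca-2,5,9-trien-1-one | O=C([Si](C)(C)c1ccccc1)/C(C)=C/C/C=C(\CCC=C)COCc1ccc(OC)cc1 | intermediate
15 | (1S,2E,5E)-1-[dimethyl(phenyl)silyl]-6-{[(4-methoxybenzyl)oxy]methyl}-2-methyldeca-2,5,9-trien-1-ol | O[C@@H]([Si](C)(C)c1ccccc1)/C(C)=C/C/C=C(\CCC=C)COCc1ccc(OC)cc1 | intermediate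
16 | 2-methylidenepropane-1,3-diol | C=C(CO)CO | starting material
17 | 2-{[(tert-butyldiphenylsilyl)oxy]methyl}prop-2-en-1-ol | C=C(CO)CO[Si](c1ccccc1)(c1ccccc1)C(C)(C)C | intermediate
18 | 2-{[(tert-butyldiphenylsilyl)oxy]methyl}prop-2-enal | C=C(C=O)CO[Si](c1ccccc1)(c1ccccc1)C(C)(C)C | intermediate
19 | (2E,6E,9E,11S)-2-{[(tert-butyldiphenylsilyl)oxy]methyl}-11-[dimethyl(phenyl)silyl]-11-hydroxy-6-{[(4-methoxybenzyl)oxy]methyl}-10-methylundeca-2,6,9-trienal | O=C/C(CO[Si](c1ccccc1)(c1ccccc1)C(C)(C)C)=C/CC/C(COCc1ccc(OC)cc1)=C\C/C=C(\C)[C@@H](O)[Si](C)(C)c1ccccc1 | intermediate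
20 | (2E,6E,9E,11S)-2-{[(tert-butyldiphenylsilyl)oxy]methyl}-11-[dimethyl(phenyl)silyl]-11-hydroxy-6-{[(4-methoxybenzyl)oxy]methyl}-10-methylundeca-2,6,9-trienoic acid | OC(=O)/C(CO[Si](c1ccccc1)(c1ccccc1)C(C)(C)C)=C/CC/C(COCc1ccc(OC)cc1)=C\C/C=C(\C)[C@@H](O)[Si](C)(C)c1ccccc1 | intermediate
21 | mixed anhydride of 20 with 2-methyl-6-nitrobenzoic acid | Cc1cccc([N+](=O)[O-])c1C(=O)OC(=O)/C(CO[Si](c1ccccc1)(c1ccccc1)C(C)(C)C)=C/CC/C(COCc1ccc(OC)cc1)=C\C/C=C(\C)[C@@H](O)[Si](C)(C)c1ccccc1 | intermediate (not isolated)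
22 | (3E,7E,10E,12S)-3-{[(tert-butyldiphenylsilyl)oxy]methyl}-12-[dimethyl(phenyl)silyl]-7-{[(4-methoxybenzyl)oxy]methyl}-11-methyl-1-oxacyclododeca-3,7,10-trien-2-one | C[Si](C)(c1ccccc1)[C@@H]1OC(=O)/C(CO[Si](c2ccccc2)(c2ccccc2)C(C)(C)C)=C/CC/C(COCc2ccc(OC)cc2)=C\C/C=C1\C | intermediate
23 | (3E,7E,10E,12S)-3-{[(tert-butyldiphenylsilyl)oxy]methyl}-12-[dimethyl(phenyl)silyl]-7-{[(4-methoxybenzyl)oxy]methyl}-11-methyl-2-methylidene-1-oxacyclododeca-3,7,10-triene | C[Si](C)(c1ccccc1)[C@@H]1OC(=C)/C(CO[Si](c2ccccc2)(c2ccccc2)C(C)(C)C)=C/CC/C(COCc2ccc(OC)cc2)=C\C/C=C1\C | intermediate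
24 | (2E,6E,9S)-2-{[(tert-butyldiphenylsilyl)oxy]methyl}-9-{(1E)-1-[dimethyl(phenyl)silyl]prop-1-en-2-yl}-6-{[(4-methoxybenzyl)oxy]methyl}cyclodeca-2,6-dien-1-one | C[Si](C)(c1ccccc1)/C=C(\C)[C@H]1C/C=C(/COCc2ccc(OC)cc2)CC/C=C(\CO[Si](c2ccccc2)(c2ccccc2)C(C)(C)C)C(=O)C1 | intermediate
25 | (2E,6E,9S)-2-{[(tert-butyldiphenylsilyl)oxy]methyl}-9-{(1E)-1-[dimethyl(phenyl)silyl]prop-1-en-2-yl}-6-(hydroxymethyl)cyclodeca-2,6-dien-1-one | C[Si](C)(c1ccccc1)/C=C(\C)[C@H]1C/C=C(/CO)CC/C=C(\CO[Si](c2ccccc2)(c2ccccc2)C(C)(C)C)C(=O)C1 | intermediate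
26 | (2E,6E,9S)-2-{[(tert-butyldiphenylsilyl)oxy]methyl}-9-{(1E)-1-[dimethyl(phenyl)silyl]prop-1-en-2-yl}-6-formylcyclodeca-2,6-dien-1-one | C[Si](C)(c1ccccc1)/C=C(\C)[C@H]1C/C=C(/C=O)CC/C=C(\CO[Si](c2ccccc2)(c2ccccc2)C(C)(C)C)C(=O)C1 | intermediate
27 | (2E,6E,9S)-2-{[(tert-butyldiphenylsilyl)oxy]methyl}-6-carboxy-9-{(1E)-1-[dimethyl(phenyl)silyl]prop-1-en-2-yl}cyclodeca-2,6-dien-1-one | C[Si](C)(c1ccccc1)/C=C(\C)[C@H]1C/C=C(/C(=O)O)CC/C=C(\CO[Si](c2ccccc2)(c2ccccc2)C(C)(C)C)C(=O)C1 | intermediate
28 | (2E,6E,9S)-2-{[(tert-butyldiphenylsilyl)oxy]methyl}-9-{(1E)-1-[dimethyl(phenyl)silyl]prop-1-en-2-yl}-6-(methoxycarbonyl)cyclodeca-2,6-dien-1-one | C[Si](C)(c1ccccc1)/C=C(\C)[C@H]1C/C=C(/C(=O)OC)CC/C=C(\CO[Si](c2ccccc2)(c2ccccc2)C(C)(C)C)C(=O)C1 | intermediate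
29 | (2E,6E,9S)-2-{[(tert-butyldiphenylsilyl)oxy]methyl}-6-(methoxycarbonyl)-9-(prop-1-en-2-yl)cyclodeca-2,6-dien-1-one | C=C(C)[C@H]1C/C=C(/C(=O)OC)CC/C=C(\CO[Si](c2ccccc2)(c2ccccc2)C(C)(C)C)C(=O)C1 | intermediate
30 | methyl (1S,2E,6E,9S)-2-{[(tert-butyldiphenylsilyl)oxy]methyl}-1-hydroxy-9-(prop-1-en-2-yl)cyclodeca-2,6-diene-6-carboxylate | C=C(C)[C@H]1C/C=C(/C(=O)OC)CC/C=C(\CO[Si](c2ccccc2)(c2ccccc2)C(C)(C)C)[C@@H](O)C1 | intermediate
31 | methyl (1S,2E,6E,9S)-1-acetoxy-2-{[(tert-butyldiphenylsilyl)oxy]methyl}-9-(prop-1-en-2-yl)cyclodeca-2,6-diene-6-carboxylate | C=C(C)[C@H]1C/C=C(/C(=O)OC)CC/C=C(\CO[Si](c2ccccc2)(c2ccccc2)C(C)(C)C)[C@@H](OC(C)=O)C1 | intermediate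
32 | methyl (1S,2E,6E,9S)-1-acetoxy-2-(hydroxymethyl)-9-(prop-1-en-2-yl)cyclodeca-2,6-diene-6-carboxylate | C=C(C)[C@H]1C/C=C(/C(=O)OC)CC/C=C(\CO)[C@@H](OC(C)=O)C1 | intermediate
33 | 7R,8S-epoxide of 32 (project locants 1S,7R,8S,9S; C9 acetate, C15 free hydroxymethyl on C8, C14 methyl ester) | C=C(C)[C@H]1C/C=C(/C(=O)OC)CC[C@H]2O[C@]2(CO)[C@@H](OC(C)=O)C1 | intermediate
34 | (R)-2-methylbutanoic acid | CC[C@@H](C)C(=O)O | starting material
35 | O-acylisourea from 34 and EDC | CC[C@@H](C)C(=O)OC(=NCC)NCCCN(C)C | intermediate (not isolated)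
36 | CNP0352790.1 (project locants 1S,7R,8S,9S; C9 acetate, C14 methyl ester, C15 (2R)-2-methylbutanoate, 7,8-epoxide, isopropenyl on C1) | C=C(C)[C@H]1C/C=C(/C(=O)OC)CC[C@H]2O[C@]2(COC(=O)[C@H](C)CC)[C@@H](OC(C)=O)C1 | target

**Step count and risks**

Total step count: 26. Longest linear sequence: 24 (steps 1–9 and 12–26).

Steps most likely to fail:

1. Step 16 (proposed new method). The sigmatropic shift may only turn over at a temperature at which the 1,5-diene of the product undergoes Cope rearrangement or the acid-sensitive alkoxydiene is hydrolysed. An incomplete preference for the silyl-pseudoequatorial array would also erode the configuration at C1. The fallback uses known chemistry, a palladium-catalysed intramolecular allylic alkylation (Tsuji–Trost macrocyclisation), and sets out from enal 19. Methyl chloroformate and pyridine convert the C12 hydroxyl into the methyl carbonate F1. Aldol addition of the lithium enolate of methyl acetate to the C9 aldehyde at −78 °C gives the β-hydroxy ester F2, and Dess–Martin oxidation gives the β-keto ester F3. Pd(PPh3)4 with dppe in THF at high dilution ionises the α-silyl allylic carbonate. The β-keto ester carbon C10 then attacks the allyl terminus remote from silicon (C1), anti to palladium, so that the overall 1,3-transfer has the same sense as the sigmatropic route and closes the ten-membered ring as the cyclic β-keto ester F4. Krapcho dealkoxycarbonylation (LiCl, wet DMSO) comes back to the route at 24.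

2. Step 25. The chiral catalyst must override the conformational bias of the E-cyclodecene, which exposes only one olefin face in each conformer, and the substitution pattern (C6 cis to the carbinol arm) is the slow class for this catalyst. Poor facial selectivity or stalled turnover is therefore possible.

3. Step 22. Reagent control may be insufficient on the twisted medium-ring enone, whose peripheral face is fixed by the ring, and conjugate reduction may compete. The fallback sets out from enone 29: Luche reduction (NaBH4, CeCl3, MeOH, −78 °C) proceeds under control of the ring conformation. Should it deliver the 9R alcohol F5, Mitsunobu inversion with acetic acid (PPh3, DIAD) installs the acetate with inversion and comes back to the route at 31.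

**Further compounds**

F1 | step 16 | C12 methyl carbonate of enal 19 | O=C/C(CO[Si](c1ccccc1)(c1ccccc1)C(C)(C)C)=C/CC/C(COCc1ccc(OC)cc1)=C\C/C=C(\C)[C@@H](OC(=O)OC)[Si](C)(C)c1ccccc1
F2 | step 16 | β-hydroxy ester from F1 and methyl acetate (C9 carbinol epimers) | COC(=O)CC(O)/C(CO[Si](c1ccccc1)(c1ccccc1)C(C)(C)C)=C/CC/C(COCc1ccc(OC)cc1)=C\C/C=C(\C)[C@@H](OC(=O)OC)[Si](C)(C)c1ccccc1
F3 | step 16 | β-keto ester (C9 ketone, C10 methylene, methyl ester) | COC(=O)CC(=O)/C(CO[Si](c1ccccc1)(c1ccccc1)C(C)(C)C)=C/CC/C(COCc1ccc(OC)cc1)=C\C/C=C(\C)[C@@H](OC(=O)OC)[Si](C)(C)c1ccccc1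
F4 | step 16 | ten-membered β-keto ester (24 with CO2Me on C10) | C[Si](C)(c1ccccc1)/C=C(\C)[C@H]1C/C=C(/COCc2ccc(OC)cc2)CC/C=C(\CO[Si](c2ccccc2)(c2ccccc2)C(C)(C)C)C(=O)C1C(=O)OC
F5 | step 22 | 9R epimer of alcohol 30 | C=C(C)[C@H]1C/C=C(/C(=O)OC)CC/C=C(\CO[Si](c2ccccc2)(c2ccccc2)C(C)(C)C)[C@H](O)C1
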